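**Plan**

- Feature: in the central ring (C1 carries the hexanoyl group, numbered on to C6) C2, C4 and C6 bear oxygen and C1, C3 and C5 bear carbon. Ring plus side-chain carbonyl is therefore a folded 3,5,7-trioxo ester chain (hexanoyl C=O, then three two-carbon units), and the arms on C3/C5 make the two inner chain carbons tertiary.
- Cuts, in retrosynthetic order: the two enol O–CH3 bonds; arene bond C1–C6 (Claisen closure); chain bonds C6–C7, C4–C5 and C2–C3 (chain numbered from the ester carbon); in each arm the bond from the stereogenic CH to the syncarpic ring carbon.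
- Forward: syncarpic acid (both outer rings) adds to two enals; the lactols are oxidised and opened to an ester (isopropyl arm) and an N-methoxy-N-methylamide (isobutyl arm); the chain is joined at C2–C3, then C4–C5, then C6–C7; the central ring, the only ring built, closes in step 14; demethylation ends the route.
- Stereochemistry: both arm centres are set by iminium-ion catalysis with the same (S)-diarylprolinol silyl ether. They carry no acidic hydrogen, and the methyl enol ethers block retro-Michael loss. The chain α-centres are epimer mixtures that become sp2 on aromatisation.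

Key step: step 14

Remark: the facial sense in steps 4 and 7 is taken from the usual shielding model of the s-trans (E)-iminium ion (attack anti to the CPh2(OSiMe3) group); if the opposite sense were found, the (R)-catalyst would be used in both steps.
Remark: the lactol carbon of 9 and 14 and the chain α-carbons of 18, 20 and 23 are left unassigned (epimer mixtures); chain numbering (C1 = ester carbon, C7 = hexanoyl carbonyl) is used for 18, 20 and 23, arene numbering for 24 and 25.
Remark: compounds 1, 4, 5, 7, 19 and 21 are taken as purchased.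

**Route**

Step 1
Reactants: 1 2,4,6-trihydroxyacetophenone
Product: 2 2-acetyl-3-hydroxy-4,4,6,6-tetramethylcyclohex-2-ene-1,5-dione (acetylsyncarpic acid)
Conditions: NaOMe, MeI (excess), MeOH, reflux
Reagents that add atoms: iodomethane, CI
Why: Exhaustive enolate C-methylation of the acylphloroglucinol takes place twice at each of the two free ring carbons, since each first methylation leaves an enolisable 1,3-dicarbonyl position, and stops at the non-aromatic gem-dimethyl trione.

Step 2
Reactants: 2 acetylsyncarpic acid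
Product: 3 syncarpic acid (2,2,4,4-tetramethylcyclohexane-1,3,5-trione)
Conditions: 6 M aq. HCl, reflux
Reagents that add atoms: none
Why: Acid-mediated retro-Claisen deacylation of the 2-acyl-1,3-dione (water adds to the exocyclic acetyl carbonyl and the trione enol leaves) removes the acetyl group as acetic acid.

Step 3
Reactants: 4 3-methylbutanal; 5 (triphenylphosphoranylidene)acetaldehyde
Product: 6 (2E)-5-methylhex-2-enal
Conditions: PhMe, 80 °C
Reagents that add atoms: none
Why: Wittig reaction of a stabilised formyl ylide with an aliphatic aldehyde gives the two-carbon-extended (E)-enal, a slight excess of 4 keeping a second homologation down.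

Step 4
Reactants: 3 syncarpic acid; 7 (2E)-4-methylpent-2-enal
Product: 9 (4S)-2-hydroxy-6,6,8,8-tetramethyl-4-(propan-2-yl)-3,4-dihydro-2H-chromene-5,7(6H,8H)-dione (lactol of the isopropyl arm), via open-chain aldehyde 8 (not isolated)
Conditions: (S)-2-[diphenyl(trimethylsilyloxy)methyl]pyrrolidine (10 mol %), CH2Cl2, 0 °C → rt
Reagents that add atoms: none
Why: Iminium-ion-catalysed Michael addition of a cyclic 1,3-dicarbonyl compound to an enal, in which the CPh2(OSiMe3) group shields one face of the (E)-iminium ion so that the enol carbon of 3 adds to the open face of C3 and sets the (S)-centre, the adduct then closing to the lactol.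

Step 5
Reactants: 9 lactol of the isopropyl arm
Product: 10 (4S)-6,6,8,8-tetramethyl-4-(propan-2-yl)-3,4-dihydro-2H-chromene-2,5,7(6H,8H)-trione (enol lactone)
Conditions: TEMPO (2,2,6,6-tetramethylpiperidin-1-oxyl, 20 mol %), PhI(OAc)2, CH2Cl2, rt
Reagents that add atoms: none
Why: Oxoammonium oxidation of a lactol to a lactone converts the hemiacetal C–H into the carbonyl and leaves the electron-poor enol ether double bond and the remote stereocentre untouched.

Step 6
Reactants: 10 enol lactone of the isopropyl arm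
Product: 12 methyl (3S)-3-(2-methoxy-3,3,5,5-tetramethyl-4,6-dioxocyclohex-1-en-1-yl)-4-methylpentanoate, via enol methyl ester 11 (not isolated)
Conditions: NaOMe, MeOH, 0 °C; AcOH; then Me3SiCHN2, PhMe–MeOH, 0 °C → rt
Reagents that add atoms: sodium methoxide, [Na+].[O-]C; (trimethylsilyl)diazomethane, C[Si](C)(C)C=[N+]=[N-]
Why: Methanolysis of the enol lactone, an activated ester, followed by diazoalkane O-methylation of the liberated vinylogous acid gives one enol ether, because the two enol oxygens are interchanged by rotation about the bond to the stereocentre.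

Step 7
Reactants: 3 syncarpic acid; 6 (2E)-5-methylhex-2-enal
Product: 14 (4R)-2-hydroxy-6,6,8,8-tetramethyl-4-(2-methylpropyl)-3,4-dihydro-2H-chromene-5,7(6H,8H)-dione (lactol of the isobutyl arm), via open-chain aldehyde 13 (not isolated)
Conditions: (S)-2-[diphenyl(trimethylsilyloxy)methyl]pyrrolidine (10 mol %), CH2Cl2, 0 °C → rt
Reagents that add atoms: none
Why: The same iminium-ion-catalysed Michael addition with the same catalyst enantiomer delivers the same spatial arrangement at C3 of the enal, here named (R) only because the substituent priorities change.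

Step 8
Reactants: 14 lactol of the isobutyl arm
Product: 15 (4R)-6,6,8,8-tetramethyl-4-(2-methylpropyl)-3,4-dihydro-2H-chromene-2,5,7(6H,8H)-trione (enol lactone)
Conditions: TEMPO (20 mol %), PhI(OAc)2, CH2Cl2, rt
Reagents that add atoms: none
Why: Oxoammonium lactol-to-lactone oxidation, as in step 5.

Step 9
Reactants: 15 enol lactone of the isobutyl arm
Product: 17 (3R)-N-methoxy-3-(2-methoxy-3,3,5,5-tetramethyl-4,6-dioxocyclohex-1-en-1-yl)-N,5-dimethylhexanamide, via enol amide 16 (not isolated)
Conditions: MeNH(OMe)·HCl, iPrMgCl, THF, −20 → 0 °C; aq. HCl work-up; then Me3SiCHN2, PhMe–MeOH, 0 °C → rt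
Reagents that add atoms: N,O-dimethylhydroxylamine hydrochloride, Cl.CNOC; (trimethylsilyl)diazomethane, C[Si](C)(C)C=[N+]=[N-]
Why: Aminolysis of the activated enol lactone by the chloromagnesium amide of N,O-dimethylhydroxylamine gives the N-methoxy-N-methylamide, the ring ketones being shielded by their quaternary neighbours, and diazoalkane O-methylation then caps the freed enol.

Step 10
Reactants: 12 ester of the isopropyl arm; 17 amide of the isobutyl arm
Product: 18 methyl (5R)-5-(2-methoxy-3,3,5,5-tetramethyl-4,6-dioxocyclohex-1-en-1-yl)-2-[(1R)-1-(2-methoxy-3,3,5,5-tetramethyl-4,6-dioxocyclohex-1-en-1-yl)-2-methylpropyl]-7-methyl-3-oxooctanoate (epimers at C2)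
Conditions: LiN(iPr)2, THF, −78 °C; then 17, −78 → −20 °C; AcOH
Reagents that add atoms: none
Why: Crossed Claisen condensation in its N-methoxy-N-methylamide form, in which the preformed lithium enolate of 12 adds to the amide carbonyl and the chelated tetrahedral adduct survives until the quench, so that neither over-addition nor loss of enolate to the acidic β-keto ester occurs.

Step 11
Reactants: 18 β-keto ester; 19 N-methoxy-N-methylacetamide
Product: 20 methyl 2-[(1R)-1-(2-methoxy-3,3,5,5-tetramethyl-4,6-dioxocyclohex-1-en-1-yl)-2-methylpropyl]-4-[(1R)-1-(2-methoxy-3,3,5,5-tetramethyl-4,6-dioxocyclohex-1-en-1-yl)-3-methylbutyl]-3,5-dioxohexanoate (epimers at C2 and C4)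
Conditions: LiN(iPr)2 (2.3 equiv), THF, −78 → 0 °C; then 19, −78 → 0 °C; AcOH
Reagents that add atoms: none
Why: γ-Acylation of a β-keto ester dianion, in which the more basic carbanion at C4, the only γ-position, attacks the small amide and the chelated adduct releases the ketone only on quench.

Step 12
Reactants: 21 hexanoyl chloride
Product: 22 N-methoxy-N-methylhexanamide
Conditions: MeNH(OMe)·HCl, pyridine, CH2Cl2, 0 °C → rt
Reagents that add atoms: N,O-dimethylhydroxylamine hydrochloride, Cl.CNOC
Why: N-Acylation of N,O-dimethylhydroxylamine by an acid chloride is a routine amide formation.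

Step 13
Reactants: 20 3,5-dioxo ester; 22 N-methoxy-N-methylhexanamide
Product: 23 methyl 2-[(1R)-1-(2-methoxy-3,3,5,5-tetramethyl-4,6-dioxocyclohex-1-en-1-yl)-2-methylpropyl]-4-[(1R)-1-(2-methoxy-3,3,5,5-tetramethyl-4,6-dioxocyclohex-1-en-1-yl)-3-methylbutyl]-3,5,7-trioxododecanoate (epimers at C2 and C4)
Conditions: LiN(iPr)2 (3.5 equiv), THF, −78 → −20 °C; then 22, −78 → 0 °C; AcOH, −78 °C
Reagents that add atoms: none
Why: Terminal acylation of a 3,5-dioxo ester polyanion, in which the last-formed, most basic and least hindered carbanion on the C6 methyl group is acylated by the amide to give the 3,5,7-trioxo ester.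

Step 14
Reactants: 23 3,5,7-trioxo ester
Product: 24 1-{2,4,6-trihydroxy-3-[(1R)-1-(2-methoxy-3,3,5,5-tetramethyl-4,6-dioxocyclohex-1-en-1-yl)-3-methylbutyl]-5-[(1R)-1-(2-methoxy-3,3,5,5-tetramethyl-4,6-dioxocyclohex-1-en-1-yl)-2-methylpropyl]phenyl}hexan-1-one (bis(methyl enol ether) of the target)
Conditions: Mg(OMe)2 (6 equiv), MeOH, rt → 60 °C; then cold 1 M HCl
Reagents that add atoms: none
Why: Magnesium methoxide should turn 23 into a chelated polyenolate whose only unhindered nucleophilic carbon is the chain C6 methylene between the C5 and C7 ketones; this carbon attacks the ester carbonyl (chain C1), methoxide leaves, and the 2-acylcyclohexane-1,3,5-trione enolises to the aromatic triol, so that arene bond C1–C6 is formed. The closest known reaction type is the base-mediated Claisen cyclisation of 3,5,7-trioxoalkanoates (and of the 2-pyranones derived from them) to acylphloroglucinols, the laboratory counterpart of the chalcone-synthase-type polyketide fold. The six-membered ring closes in the 6-exo-trig mode, the ester C=O lying outside the new ring. No stereocentre is created: the two chain α-centres become sp2 and the two arm centres, which bear no acidic hydrogen, are not touched. The step needs Claisen closure in preference to aldol closure (chain C2 onto C7), lactonisation to the 2-pyranone and retro-Claisen cleavage: the aldol adduct would hold a quaternary C2 and cannot aromatise, so it reverts, the pyranone is reopened by methoxide, magnesium chelation keeps the 1,3-diketone units enolised and so shielded from methoxide, and aromatisation makes the Claisen path irreversible. The methyl enol ethers keep both arms from leaving by retro-Michael fragmentation in the basic medium.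

Step 15
Reactants: 24 bis(methyl enol ether)
Product: 25 1-{2,4,6-trihydroxy-3-[(1R)-1-(2-hydroxy-3,3,5,5-tetramethyl-4,6-dioxocyclohex-1-en-1-yl)-3-methylbutyl]-5-[(1R)-1-(2-hydroxy-3,3,5,5-tetramethyl-4,6-dioxocyclohex-1-en-1-yl)-2-methylpropyl]phenyl}hexan-1-one
Conditions: BBr3 (10 equiv), CH2Cl2, −78 → 0 °C; then H2O, 0 °C
Reagents that add atoms: none
Why: Lewis acid-mediated O-demethylation, in which BBr3 binds the carbonyl oxygen of each vinylogous ester and bromide attacks the methyl group (SN2), while the phenols are held as non-nucleophilic aryloxyboranes, so that the chromene-forming attack on the ring β-carbon is avoided at low temperature and the arm centres are untouched.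

**Compound list**

1 | 2,4,6-trihydroxyacetophenone | CC(=O)c1c(O)cc(O)cc1O | starting material
2 | 2-acetyl-3-hydroxy-4,4,6,6-tetramethylcyclohex-2-ene-1,5-dione (acetylsyncarpic acid) | CC(=O)C1=C(O)C(C)(C)C(=O)C(C)(C)C1=O | intermediate
3 | syncarpic acid (2,2,4,4-tetramethylcyclohexane-1,3,5-trione) | CC1(C)C(=O)CC(=O)C(C)(C)C1=O | intermediate
4 | 3-methylbutanal (isovaleraldehyde) | CC(C)CC=O | starting material
5 | (triphenylphosphoranylidene)acetaldehyde | O=CC=P(c1ccccc1)(c1ccccc1)c1ccccc1 | starting material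
6 | (2E)-5-methylhex-2-enal | CC(C)C/C=C/C=O | intermediate
7 | (2E)-4-methylpent-2-enal | CC(C)/C=C/C=O | starting material
8 | (3S)-3-(2-hydroxy-3,3,5,5-tetramethyl-4,6-dioxocyclohex-1-en-1-yl)-4-methylpentanal (open-chain Michael adduct) | O=CC[C@@H](C(C)C)C1=C(O)C(C)(C)C(=O)C(C)(C)C1=O | intermediate (not isolated)
9 | (4S)-2-hydroxy-6,6,8,8-tetramethyl-4-(propan-2-yl)-3,4-dihydro-2H-chromene-5,7(6H,8H)-dione (epimers at C2) | OC1C[C@@H](C(C)C)C2=C(O1)C(C)(C)C(=O)C(C)(C)C2=O | intermediate
10 | (4S)-6,6,8,8-tetramethyl-4-(propan-2-yl)-3,4-dihydro-2H-chromene-2,5,7(6H,8H)-trione | O=C1C[C@@H](C(C)C)C2=C(O1)C(C)(C)C(=O)C(C)(C)C2=O | intermediate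
11 | methyl (3S)-3-(2-hydroxy-3,3,5,5-tetramethyl-4,6-dioxocyclohex-1-en-1-yl)-4-methylpentanoate | COC(=O)C[C@@H](C(C)C)C1=C(O)C(C)(C)C(=O)C(C)(C)C1=O | intermediate (not isolated)
12 | methyl (3S)-3-(2-methoxy-3,3,5,5-tetramethyl-4,6-dioxocyclohex-1-en-1-yl)-4-methylpentanoate | COC(=O)C[C@@H](C(C)C)C1=C(OC)C(C)(C)C(=O)C(C)(C)C1=O | intermediate
13 | (3R)-3-(2-hydroxy-3,3,5,5-tetramethyl-4,6-dioxocyclohex-1-en-1-yl)-5-methylhexanal (open-chain Michael adduct) | O=CC[C@@H](CC(C)C)C1=C(O)C(C)(C)C(=O)C(C)(C)C1=O | intermediate (not isolated)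
14 | (4R)-2-hydroxy-6,6,8,8-tetramethyl-4-(2-methylpropyl)-3,4-dihydro-2H-chromene-5,7(6H,8H)-dione (epimers at C2) | OC1C[C@@H](CC(C)C)C2=C(O1)C(C)(C)C(=O)C(C)(C)C2=O | intermediate
15 | (4R)-6,6,8,8-tetramethyl-4-(2-methylpropyl)-3,4-dihydro-2H-chromene-2,5,7(6H,8H)-trione | O=C1C[C@@H](CC(C)C)C2=C(O1)C(C)(C)C(=O)C(C)(C)C2=O | intermediate
16 | (3R)-3-(2-hydroxy-3,3,5,5-tetramethyl-4,6-dioxocyclohex-1-en-1-yl)-N-methoxy-N,5-dimethylhexanamide | CON(C)C(=O)C[C@@H](CC(C)C)C1=C(O)C(C)(C)C(=O)C(C)(C)C1=O | intermediate (not isolated)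
17 | (3R)-N-methoxy-3-(2-methoxy-3,3,5,5-tetramethyl-4,6-dioxocyclohex-1-en-1-yl)-N,5-dimethylhexanamide | CON(C)C(=O)C[C@@H](CC(C)C)C1=C(OC)C(C)(C)C(=O)C(C)(C)C1=O | intermediate
18 | methyl (5R)-5-(2-methoxy-3,3,5,5-tetramethyl-4,6-dioxocyclohex-1-en-1-yl)-2-[(1R)-1-(2-methoxy-3,3,5,5-tetramethyl-4,6-dioxocyclohex-1-en-1-yl)-2-methylpropyl]-7-methyl-3-oxooctanoate (epimers at C2) | COC(=O)C([C@H](C1=C(OC)C(C)(C)C(=O)C(C)(C)C1=O)C(C)C)C(=O)C[C@@H](CC(C)C)C1=C(OC)C(C)(C)C(=O)C(C)(C)C1=O | intermediate
19 | N-methoxy-N-methylacetamide | CC(=O)N(C)OC | starting material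
20 | methyl 2-[(1R)-1-(2-methoxy-3,3,5,5-tetramethyl-4,6-dioxocyclohex-1-en-1-yl)-2-methylpropyl]-4-[(1R)-1-(2-methoxy-3,3,5,5-tetramethyl-4,6-dioxocyclohex-1-en-1-yl)-3-methylbutyl]-3,5-dioxohexanoate (epimers at C2, C4) | COC(=O)C([C@H](C1=C(OC)C(C)(C)C(=O)C(C)(C)C1=O)C(C)C)C(=O)C([C@@H](CC(C)C)C1=C(OC)C(C)(C)C(=O)C(C)(C)C1=O)C(C)=O | intermediate
21 | hexanoyl chloride | CCCCCC(=O)Cl | starting material
22 | N-methoxy-N-methylhexanamide | CCCCCC(=O)N(C)OC | intermediate
23 | methyl 2-[(1R)-1-(2-methoxy-3,3,5,5-tetramethyl-4,6-dioxocyclohex-1-en-1-yl)-2-methylpropyl]-4-[(1R)-1-(2-methoxy-3,3,5,5-tetramethyl-4,6-dioxocyclohex-1-en-1-yl)-3-methylbutyl]-3,5,7-trioxododecanoate (epimers at C2, C4) | CCCCCC(=O)CC(=O)C([C@@H](CC(C)C)C1=C(OC)C(C)(C)C(=O)C(C)(C)C1=O)C(=O)C([C@H](C1=C(OC)C(C)(C)C(=O)C(C)(C)C1=O)C(C)C)C(=O)OC | intermediate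
24 | 1-{2,4,6-trihydroxy-3-[(1R)-1-(2-methoxy-3,3,5,5-tetramethyl-4,6-dioxocyclohex-1-en-1-yl)-3-methylbutyl]-5-[(1R)-1-(2-methoxy-3,3,5,5-tetramethyl-4,6-dioxocyclohex-1-en-1-yl)-2-methylpropyl]phenyl}hexan-1-one | CCCCCC(=O)c1c(O)c([C@@H](CC(C)C)C2=C(OC)C(C)(C)C(=O)C(C)(C)C2=O)c(O)c([C@H](C2=C(OC)C(C)(C)C(=O)C(C)(C)C2=O)C(C)C)c1O | intermediate
25 | 1-{2,4,6-trihydroxy-3-[(1R)-1-(2-hydroxy-3,3,5,5-tetramethyl-4,6-dioxocyclohex-1-en-1-yl)-3-methylbutyl]-5-[(1R)-1-(2-hydroxy-3,3,5,5-tetramethyl-4,6-dioxocyclohex-1-en-1-yl)-2-methylpropyl]phenyl}hexan-1-one | CCCCCC(=O)c1c(O)c([C@@H](CC(C)C)C2=C(O)C(C)(C)C(=O)C(C)(C)C2=O)c(O)c([C@H](C2=C(O)C(C)(C)C(=O)C(C)(C)C2=O)C(C)C)c1O | target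

**Count**

Total: 15 steps. Longest linear sequence: 10 steps (1, 2, 4, 5, 6, 10, 11, 13, 14, 15; the isobutyl-arm branch 1, 2, 7, 8, 9, 10, 11, 13, 14, 15 is equally long).

**Steps most likely to fail**

Step 13 (hexanoylation of the polyanion of 20). The two crowded tertiary C–H sites (chain C2 and C4) may be deprotonated slowly or only in part; proton transfer from them would then quench the terminal enolate, and the hexanoyl group would not be transferred cleanly. The fallback sets out from 20 and comes back at 24. Lactonisation of 20 with DBU (1,8-diazabicyclo[5.4.0]undec-7-ene) in toluene at 80 °C, with loss of methanol, should give the 4-hydroxy-6-methyl-2-pyranone F1. In F1 chain C2 and C4 are ring sp2 carbons, and only the 4-hydroxyl and the 6-methyl group remain acidic. Its dianion (LiN(iPr)2, THF, −78 °C) would be acylated on the 6-methyl group by 22 to give the 6-(2-oxoheptyl)-2-pyranone F2. Mg(OMe)2 in methanol then opens the lactone of F2 to the magnesium chelate of 23 in the flask, which closes as in step 14 to 24.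

Step 11 (γ-acetylation of the dianion of 18). The γ-carbanion lies next to a fully substituted arm carbon and may add too slowly to the amide carbonyl; proton transfer from the acetyl CH3 of 19 would then take over and return 18. The fallback sets out from 18 and comes back at 20. The same dianion would be added at −78 °C to acetaldehyde, a far stronger electrophile, to give the aldol, the 5-hydroxy-3-oxohexanoate F3. The β-hydroxy ketone of F3 would then be oxidised to the 1,3-diketone with 2-iodoxybenzoic acid in ethyl acetate at 75 °C, giving 20.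

Step 14 (ring closure). The methyl ester, flanked by the tertiary chain C2, may be attacked too slowly by the C6 enolate, so that methoxide-induced retro-Claisen cleavage of the doubly α-substituted tricarbonyl chain uses up the material before the ring closes. The fallback sets out from 10 and comes back at 24. It changes the electrophilic end to a thioester, as in the enzymatic fold, and closes the ring without alkoxide.
- Opening of 10 with lithium 2-methylpropane-2-thiolate in THF would give the enol thioester F4, which is O-methylated with Me3SiCHN2 to the S-tert-butyl thioester F5.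
- The operations of steps 10, 11 and 13 (enolate acylation by 17, dianion acetylation by 19, polyanion hexanoylation by 22) would then give the β-keto thioester F6, the 3,5-dioxo thioester F7 and the 3,5,7-trioxo thioester F8.
- Soft enolisation of F8 with MgBr2·OEt2 and iPr2NEt in CH2Cl2 at rt should bring about the same closure of chain C6 onto C1 with loss of 2-methylpropane-2-thiol and give 24.

Further compounds
F1 | step 13 | 4-hydroxy-5-[(1R)-1-(2-methoxy-3,3,5,5-tetramethyl-4,6-dioxocyclohex-1-en-1-yl)-3-methylbutyl]-3-[(1S)-1-(2-methoxy-3,3,5,5-tetramethyl-4,6-dioxocyclohex-1-en-1-yl)-2-methylpropyl]-6-methyl-2H-pyran-2-one (same spatial arrangement as in 20; the descriptor of the isopropyl arm changes with the priorities) | CC1=C([C@@H](CC(C)C)C2=C(OC)C(C)(C)C(=O)C(C)(C)C2=O)C(O)=C([C@H](C2=C(OC)C(C)(C)C(=O)C(C)(C)C2=O)C(C)C)C(=O)O1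
F2 | step 13 | 4-hydroxy-5-[(1R)-1-(2-methoxy-3,3,5,5-tetramethyl-4,6-dioxocyclohex-1-en-1-yl)-3-methylbutyl]-3-[(1S)-1-(2-methoxy-3,3,5,5-tetramethyl-4,6-dioxocyclohex-1-en-1-yl)-2-methylpropyl]-6-(2-oxoheptyl)-2H-pyran-2-one | CCCCCC(=O)CC1=C([C@@H](CC(C)C)C2=C(OC)C(C)(C)C(=O)C(C)(C)C2=O)C(O)=C([C@H](C2=C(OC)C(C)(C)C(=O)C(C)(C)C2=O)C(C)C)C(=O)O1
F3 | step 11 | methyl 5-hydroxy-2-[(1R)-1-(2-methoxy-3,3,5,5-tetramethyl-4,6-dioxocyclohex-1-en-1-yl)-2-methylpropyl]-4-[(1R)-1-(2-methoxy-3,3,5,5-tetramethyl-4,6-dioxocyclohex-1-en-1-yl)-3-methylbutyl]-3-oxohexanoate (epimers at C2, C4, C5) | COC(=O)C([C@H](C1=C(OC)C(C)(C)C(=O)C(C)(C)C1=O)C(C)C)C(=O)C([C@@H](CC(C)C)C1=C(OC)C(C)(C)C(=O)C(C)(C)C1=O)C(C)O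
F4 | step 14 | S-tert-butyl (3S)-3-(2-hydroxy-3,3,5,5-tetramethyl-4,6-dioxocyclohex-1-en-1-yl)-4-methylpentanethioate | CC(C)(C)SC(=O)C[C@@H](C(C)C)C1=C(O)C(C)(C)C(=O)C(C)(C)C1=O
F5 | step 14 | S-tert-butyl (3S)-3-(2-methoxy-3,3,5,5-tetramethyl-4,6-dioxocyclohex-1-en-1-yl)-4-methylpentanethioate | CC(C)(C)SC(=O)C[C@@H](C(C)C)C1=C(OC)C(C)(C)C(=O)C(C)(C)C1=O
F6 | step 14 | S-tert-butyl (5R)-5-(2-methoxy-3,3,5,5-tetramethyl-4,6-dioxocyclohex-1-en-1-yl)-2-[(1R)-1-(2-methoxy-3,3,5,5-tetramethyl-4,6-dioxocyclohex-1-en-1-yl)-2-methylpropyl]-7-methyl-3-oxooctanethioate (epimers at C2) | CC(C)(C)SC(=O)C([C@H](C1=C(OC)C(C)(C)C(=O)C(C)(C)C1=O)C(C)C)C(=O)C[C@@H](CC(C)C)C1=C(OC)C(C)(C)C(=O)C(C)(C)C1=O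
F7 | step 14 | S-tert-butyl 2-[(1R)-1-(2-methoxy-3,3,5,5-tetramethyl-4,6-dioxocyclohex-1-en-1-yl)-2-methylpropyl]-4-[(1R)-1-(2-methoxy-3,3,5,5-tetramethyl-4,6-dioxocyclohex-1-en-1-yl)-3-methylbutyl]-3,5-dioxohexanethioate (epimers at C2, C4) | CC(C)(C)SC(=O)C([C@H](C1=C(OC)C(C)(C)C(=O)C(C)(C)C1=O)C(C)C)C(=O)C([C@@H](CC(C)C)C1=C(OC)C(C)(C)C(=O)C(C)(C)C1=O)C(C)=O
F8 | step 14 | S-tert-butyl 2-[(1R)-1-(2-methoxy-3,3,5,5-tetramethyl-4,6-dioxocyclohex-1-en-1-yl)-2-methylpropyl]-4-[(1R)-1-(2-methoxy-3,3,5,5-tetramethyl-4,6-dioxocyclohex-1-en-1-yl)-3-methylbutyl]-3,5,7-trioxododecanethioate (epimers at C2, C4) | CCCCCC(=O)CC(=O)C([C@@H](CC(C)C)C1=C(OC)C(C)(C)C(=O)C(C)(C)C1=O)C(=O)C([C@H](C1=C(OC)C(C)(C)C(=O)C(C)(C)C1=O)C(C)C)C(=O)SC(C)(C)C
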